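## Retrosynthetic overview

1. Cut the bond between ring C2 and the side chain: a visible-light decarboxylative Minisci-type C–H alkylation joins 3,5-diethyl-2-methoxy-4H-pyran-4-one (one free ring C–H) with the primary radical from (S)-11-acetoxydodecanoic acid. This is the last step and the new reaction.
2. The γ-pyrone is the only ring and is made before the coupling: Claisen dimer of methyl butanoate, then dianion formylation and lactonisation to the 4-hydroxy-2-pyranone, then O-methylation on the lactone carbonyl oxygen.
3. The chain acid comes from (S)-propylene oxide, which carries the only stereocentre: opening at CH2 by dec-9-enyl Grignard, acetylation in the same flask, then cleavage of the terminal alkene to CO2H.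

Assumption: salts that are only protonated or deprotonated at aqueous work-up (for example the enolate of a product) are not numbered separately; reagents and intermediates made in the flask and consumed by a further addition are numbered.

## Route

Step 1
Reactants: 1 methyl butanoate (2 equiv.)
Product: 2 methyl 2-ethyl-3-oxohexanoate
Conditions: NaH (0.6 equiv.), MeOH (cat.), THF, reflux; then aq. HCl
Reagents that add atoms: none
Why: Claisen self-condensation of an ester with two α-hydrogens, driven to completion by irreversible deprotonation of the β-keto ester product.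

Step 2
Reactants: 2 methyl 2-ethyl-3-oxohexanoate
Product: 5 3,5-diethyl-4-hydroxy-2H-pyran-2-one, via dilithium dianion of methyl 2-ethyl-3-oxohexanoate 3 (not isolated), via methyl 2-ethyl-4-formyl-3-oxohexanoate 4 (not isolated)
Conditions: LDA (2.1 equiv. per 2), THF, −78 → 0 °C; HCO2Me (0.5 equiv.), −78 °C → rt; aq. HCl; crude, DBU (1.5 equiv.), PhMe, 80 °C
Reagents that add atoms: methyl formate, COC=O
Why: Huckin–Weiler γ-acylation (crossed Claisen formylation) of the β-keto ester dianion at its more nucleophilic γ-carbon, followed by DBU-mediated lactonisation of the formyl enol onto the methyl ester, the standard triketide to 4-hydroxy-2-pyranone closure.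

Step 3
Reactants: 5 3,5-diethyl-4-hydroxy-2H-pyran-2-one
Product: 6 3,5-diethyl-2-methoxy-4H-pyran-4-one
Conditions: MeOTf (1.2 equiv.), CH2Cl2, 0 °C → rt; aq. NaHCO3
Reagents that add atoms: methyl trifluoromethanesulfonate, COS(=O)(=O)C(F)(F)F
Why: regioselective O-methylation, in which the hard electrophile alkylates the more basic lactone carbonyl oxygen of the neutral 4-hydroxy-2-pyranone and the resulting 4-hydroxy-2-methoxypyrylium loses a proton to give the α-methoxy-γ-pyrone.

Step 4
Reactants: 7 10-bromodec-1-ene, 8 (S)-2-methyloxirane ((S)-propylene oxide)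
Product: 11 (S)-tridec-12-en-2-yl acetate, via dec-9-en-1-ylmagnesium bromide 9 (not isolated), via bromomagnesium (S)-tridec-12-en-2-olate 10 (not isolated)
Conditions: Mg, THF, 40 °C; CuI (10 mol %), 8 (1.2 equiv.), −30 → 0 °C; then Ac2O (2.5 equiv.), DMAP (5 mol %), 0 °C → rt
Reagents that add atoms: acetic anhydride, CC(=O)OC(C)=O
Why: copper-catalysed SN2 opening of the terminal epoxide by the Grignard reagent at the unsubstituted CH2 leaves the C–O stereocentre of (S)-propylene oxide untouched (carbinol carbon S), and the magnesium alkoxide is acylated in situ.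

Step 5
Reactants: 11 (S)-tridec-12-en-2-yl acetate
Product: 12 (S)-11-acetoxydodecanoic acid
Conditions: RuCl3·xH2O (2 mol %), NaIO4 (4.1 equiv.), EtOAc/MeCN/H2O (2:2:3), rt
Reagents that add atoms: sodium periodate, [Na+].[O-]I(=O)(=O)=O; water, O
Why: Sharpless RuO4-catalysed oxidative cleavage of a terminal alkene to the one-carbon-shorter carboxylic acid, under which the secondary acetate and its stereocentre are inert.

Step 6
Reactants: 12 (S)-11-acetoxydodecanoic acid, 6 3,5-diethyl-2-methoxy-4H-pyran-4-one
Product: 14 (S)-11-(3,5-diethyl-6-methoxy-4-oxo-4H-pyran-2-yl)undecan-2-yl acetate, via 1,3-dioxoisoindolin-2-yl (S)-11-acetoxydodecanoate 13 (not isolated)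
Conditions: 12 (1.0 equiv.), NHPI (1.1 equiv.), DIC (1.1 equiv.), DMAP (5 mol %), CH2Cl2, rt; then 6 (2.0 equiv.), fac-Ir(ppy)3 (1 mol %), TFA (5 equiv.), MeCN, 450 nm LEDs, 25 °C
Reagents that add atoms: none
Why: Proposed new method: photocatalytic decarboxylative Minisci-type C–H alkylation of an α-methoxy-γ-pyrone, in which TFA turns 6 into its 4-hydroxy-2-methoxypyrylium form whose only unsubstituted and least donor-stabilised electrophilic carbon is the ring C–H; excited Ir(ppy)3 reduces the redox-active ester 13 to the primary alkyl radical (loss of CO2 and phthalimide anion), the radical adds at that carbon, loss of the ring proton gives an electron-rich 4-hydroxypyranyl radical, and Ir(IV) oxidises it back to the pyrylium/pyrone to close the cycle; the pyrone does not absorb at 450 nm and the remote acetate stereocentre is not involved; closest known reaction type: visible-light decarboxylative Minisci alkylation of protonated N-heteroarenes with N-(acyloxy)phthalimides.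

## Compound list

1 | methyl butanoate | CCCC(=O)OC | starting material
2 | methyl 2-ethyl-3-oxohexanoate | CCCC(=O)C(CC)C(=O)OC | intermediate
3 | dilithium dianion of methyl 2-ethyl-3-oxohexanoate | CCC=C([O-])C(CC)=C([O-])OC.[Li+].[Li+] | intermediate
4 | methyl 2-ethyl-4-formyl-3-oxohexanoate | CCC(C=O)C(=O)C(CC)C(=O)OC | intermediate
5 | 3,5-diethyl-4-hydroxy-2H-pyran-2-one | CCc1coc(=O)c(CC)c1O | intermediate
6 | 3,5-diethyl-2-methoxy-4H-pyran-4-one | CCc1coc(OC)c(CC)c1=O | intermediate
7 | 10-bromodec-1-ene | C=CCCCCCCCCBr | starting material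
8 | (S)-2-methyloxirane | C[C@H]1CO1 | starting material
9 | dec-9-en-1-ylmagnesium bromide | C=CCCCCCCCC[Mg]Br | intermediate
10 | bromomagnesium (S)-tridec-12-en-2-olate | C=CCCCCCCCCC[C@H](C)O[Mg]Br | intermediate
11 | (S)-tridec-12-en-2-yl acetate | C=CCCCCCCCCC[C@H](C)OC(C)=O | intermediate
12 | (S)-11-acetoxydodecanoic acid | OC(=O)CCCCCCCCC[C@H](C)OC(C)=O | intermediate
13 | 1,3-dioxoisoindolin-2-yl (S)-11-acetoxydodecanoate | O=C(CCCCCCCCC[C@H](C)OC(C)=O)ON1C(=O)c2ccccc2C1=O | intermediate
14 | (S)-11-(3,5-diethyl-6-methoxy-4-oxo-4H-pyran-2-yl)undecan-2-yl acetate | CCc1c(CCCCCCCCC[C@H](C)OC(C)=O)oc(OC)c(CC)c1=O | target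

## Step count and risks

Total step count: 6. Longest linear sequence: 4 steps (1 → 2 → 3 → 6); the chain branch is 3 steps (4 → 5 → 6).

Steps most likely to fail:

**Step 6 (the new C–H alkylation).** The primary radical may add too slowly to the weakly basic pyrone, or the pyrylium may be reduced in competition with the redox-active ester. The fallback uses known chemistry, sets out from 12 and comes back at 14. 12 is activated with CDI (THF, rt) to the acyl imidazole (S)-12-(1H-imidazol-1-yl)-12-oxododecan-2-yl acetate F1. F1 is added at −78 °C to dianion 3 (2.2 equiv., made from 2 and LDA as in step 2); the acyl imidazole is far more electrophilic than the secondary acetate, and the product is the triketide methyl (S)-15-acetoxy-2,4-diethyl-3,5-dioxohexadecanoate F2. DBU in toluene closes F2 to (S)-11-(3,5-diethyl-4-hydroxy-2-oxo-2H-pyran-6-yl)undecan-2-yl acetate F3. MeOTf in CH2Cl2, as in step 3, methylates the lactone carbonyl oxygen of F3 and gives 14.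

**Step 3 (O-methylation regioselectivity).** The 4-methoxy-2-pyranone isomer may form in competition. The fallback sets out from 5 and comes back at 6, and it blocks the competing oxygen instead of relying on the reagent. TBSCl/imidazole in DMF gives 4-((tert-butyldimethylsilyl)oxy)-3,5-diethyl-2H-pyran-2-one F7, so only the lactone carbonyl oxygen is left to be alkylated. MeOTf in CH2Cl2 then gives 4-((tert-butyldimethylsilyl)oxy)-3,5-diethyl-2-methoxypyrylium trifluoromethanesulfonate F8, which is desilylated on aqueous NaHCO3 (or KF) work-up to 6.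

**Step 2 (γ-formylation of a hindered, α-branched dianion).** Proton transfer to the dianion may outrun acylation. The fallback sets out from 2 and comes back at 4, replacing the dianion Claisen by a Lewis-acid vinylogous Mukaiyama reaction. TMSOTf/Et3N converts 2 into methyl 2-ethyl-3-((trimethylsilyl)oxy)hex-2-enoate F4. LDA then TMSCl gives the bis-silyl dienol ether 2-ethyl-1-methoxy-1,3-bis((trimethylsilyl)oxy)hexa-1,3-diene F5. Trimethyl orthoformate with catalytic TMSOTf (CH2Cl2, −78 °C) gives methyl 4-(dimethoxymethyl)-2-ethyl-3-oxohexanoate F6. Aqueous HCl/THF unmasks the aldehyde to give 4, which is cyclised with DBU as in step 2.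

Further compounds
F1 | step 6 | (S)-12-(1H-imidazol-1-yl)-12-oxododecan-2-yl acetate | O=C(CCCCCCCCC[C@H](C)OC(C)=O)n1ccnc1
F2 | step 6 | methyl (S)-15-acetoxy-2,4-diethyl-3,5-dioxohexadecanoate | COC(=O)C(CC)C(=O)C(CC)C(=O)CCCCCCCCC[C@H](C)OC(C)=O
F3 | step 6 | (S)-11-(3,5-diethyl-4-hydroxy-2-oxo-2H-pyran-6-yl)undecan-2-yl acetate | CCc1c(CCCCCCCCC[C@H](C)OC(C)=O)oc(=O)c(CC)c1O
F4 | step 2 | methyl 2-ethyl-3-((trimethylsilyl)oxy)hex-2-enoate | CCCC(O[Si](C)(C)C)=C(CC)C(=O)OC
F5 | step 2 | 2-ethyl-1-methoxy-1,3-bis((trimethylsilyl)oxy)hexa-1,3-diene | CCC=C(O[Si](C)(C)C)C(CC)=C(OC)O[Si](C)(C)C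
F6 | step 2 | methyl 4-(dimethoxymethyl)-2-ethyl-3-oxohexanoate | CCC(C(OC)OC)C(=O)C(CC)C(=O)OC
F7 | step 3 | 4-((tert-butyldimethylsilyl)oxy)-3,5-diethyl-2H-pyran-2-one | CCc1coc(=O)c(CC)c1O[Si](C)(C)C(C)(C)C
F8 | step 3 | 4-((tert-butyldimethylsilyl)oxy)-3,5-diethyl-2-methoxypyrylium trifluoromethanesulfonate | CCc1c[o+]c(OC)c(CC)c1O[Si](C)(C)C(C)(C)C.[O-]S(=O)(=O)C(F)(F)F
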